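Ring labels: A = 4-methoxyphenyl, B = 4-hydroxy-2-methoxyphenyl, C = the 2,6-dimethoxyaryl ring, D = the 4-hydroxyphenyl end of the stilbene. The chain is C1 (methine stereocentre), C2, C3 (benzylic CH2 on ring B).
Cuts: first C1–ring A (back to a C1–B bond), then C1–ring C and C2–C3 together, and last the C=C between rings C and D.
Enabling feature: C1 and C2 are a two-carbon unit held between ring C (on C1) and the C3 methylene of ring B (on C2). This is the imprint of a vinylboron ate complex that takes a migrating aryl group at its boron-bearing carbon and a carbon electrophile at its terminus.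
Forward: no ring is built. Rings C and D are joined by olefination, then ring C, the C1–C2 vinyl unit and the C3–ring B benzyl unit are merged in one three-component coupling. Ring A then replaces boron, and O-methylation and acetal removal finish the target.
Stereochemistry: C1 is created in the nickel-catalysed coupling under control of a chiral diamine ligand and is carried over with retention when boron is exchanged for ring A. The E-alkene comes from the Horner–Wadsworth–Emmons reaction.

Key step: step 9

Assumption: the sense of induction of the diamine–nickel catalyst with a benzylic electrophile cannot be predicted with certainty, so the (S,S)-ligand is written and its equally available (R,R)-antipode would be taken if a first run delivered the (1S)-boronate.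

Step 1
Reactants: 1 4-bromo-3,5-dimethoxybenzaldehyde
Product: 2 (4-bromo-3,5-dimethoxyphenyl)methanol
Conditions: NaBH4, MeOH, 0 °C
Reagents that add atoms: none
Why: Borohydride reduction of an aromatic aldehyde, to which the aryl bromide and the methyl ethers are inert.

Step 2
Reactants: 2 (4-bromo-3,5-dimethoxyphenyl)methanol
Product: 3 2-bromo-5-(bromomethyl)-1,3-dimethoxybenzene
Conditions: PBr3, CH2Cl2, 0 °C
Reagents that add atoms: phosphorus tribromide, BrP(Br)Br
Why: PBr3 bromination of a primary benzylic alcohol (SN2 on the phosphite ester) should be clean because nothing acid-labile is present.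

Step 3
Reactants: 3 2-bromo-5-(bromomethyl)-1,3-dimethoxybenzene
Product: 4 diethyl [(4-bromo-3,5-dimethoxyphenyl)methyl]phosphonate
Conditions: P(OEt)3, neat, 130 °C
Reagents that add atoms: triethyl phosphite, CCOP(OCC)OCC
Why: Michaelis–Arbuzov reaction, in which only the benzylic bromide alkylates phosphorus and the aryl bromide stays untouched without a metal catalyst.

Step 4
Reactants: 5 4-hydroxybenzaldehyde
Product: 6 4-(methoxymethoxy)benzaldehyde
Conditions: MOMCl, iPr2NEt, CH2Cl2, 0 °C → rt
Reagents that add atoms: chloromethyl methyl ether, COCCl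
Why: Williamson-type O-alkylation of an acidic phenol gives an acetal that withstands the bases, organolithiums and nickel catalyst used later.

Step 5
Reactants: 4 diethyl [(4-bromo-3,5-dimethoxyphenyl)methyl]phosphonate; 6 4-(methoxymethoxy)benzaldehyde
Product: 7 2-bromo-1,3-dimethoxy-5-[(E)-2-[4-(methoxymethoxy)phenyl]ethenyl]benzene
Conditions: KOtBu, THF, 0 °C → rt
Reagents that add atoms: none
Why: Horner–Wadsworth–Emmons olefination of a benzylic phosphonate anion with a non-enolisable aryl aldehyde, a combination that reliably favours the E-stilbene.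

Step 6
Reactants: 8 4-hydroxy-2-methoxybenzaldehyde
Product: 9 2-methoxy-4-(methoxymethoxy)benzaldehyde
Conditions: MOMCl, iPr2NEt, CH2Cl2, 0 °C → rt
Reagents that add atoms: chloromethyl methyl ether, COCCl
Why: Williamson-type O-alkylation of the only phenol, which is made acidic by the para formyl group.

Step 7
Reactants: 9 2-methoxy-4-(methoxymethoxy)benzaldehyde
Product: 10 [2-methoxy-4-(methoxymethoxy)phenyl]methanol
Conditions: NaBH4, MeOH, 0 °C
Reagents that add atoms: none
Why: Borohydride reduction of an aromatic aldehyde under basic conditions that leave the acetal intact.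

Step 8
Reactants: 10 [2-methoxy-4-(methoxymethoxy)phenyl]methanol
Product: 12 1-(chloromethyl)-2-methoxy-4-(methoxymethoxy)benzene, via benzylic mesylate 11 (not isolated)
Conditions: MsCl, iPr2NEt, CH2Cl2, 0 °C → rt; cold aq. NaHCO3 wash; used at once as a THF solution
Reagents that add atoms: methanesulfonyl chloride, CS(=O)(=O)Cl
Why: Mesylation followed by in situ nucleophilic substitution by the ammonium chloride formed, which is fast for an electron-rich benzylic mesylate, while the hindered base keeps the medium free of HCl and does not quaternise.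

Step 9
Reactants: 7 2-bromo-1,3-dimethoxy-5-[(E)-2-[4-(methoxymethoxy)phenyl]ethenyl]benzene; 12 1-(chloromethyl)-2-methoxy-4-(methoxymethoxy)benzene; 13 2-ethenyl-4,4,5,5-tetramethyl-1,3,2-dioxaborolane (vinylboronic acid pinacol ester)
Product: 16 2-[(1R)-1-{2,6-dimethoxy-4-[(E)-2-[4-(methoxymethoxy)phenyl]ethenyl]phenyl}-3-[2-methoxy-4-(methoxymethoxy)phenyl]propyl]-4,4,5,5-tetramethyl-1,3,2-dioxaborolane, via aryllithium 14 (not isolated), via lithium vinylboronate complex 15 (not isolated)
Conditions: 7, t-BuLi (2.0 equiv), THF, −78 °C; 13, −78 °C → rt; NiBr2(MeOCH2CH2OMe) (10 mol %), (S,S)-N,N'-dimethyl-1,2-diphenylethane-1,2-diamine (12 mol %), 12 (slow addition), THF, 0 °C → rt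
Reagents that add atoms: tert-butyllithium, [Li]C(C)(C)C (gives only the lithium of 14 and 15; nothing of it stays in 16)
Why: Proposed new method: the nickel dibromide is reduced by a little of 15 to zerovalent nickel, which inserts into the C–Cl bond of 12; loss of chloride to lithium leaves a cationic η3-benzyl divalent nickel–diamine complex that binds the vinyl group of 15 as a π-acid and so provokes 1,2-migration of ring C from boron to the boron-bearing carbon (C1), anti to the metal, while the terminal carbon (C2) bonds to nickel, and reductive elimination of the benzyl and β-boryl alkyl ligands forms the C2–C3 bond. The closest known reaction type is the enantioselective nickel- or palladium-catalysed conjunctive cross-coupling of vinylboron ate complexes, established with aryl, alkenyl and simple alkyl electrophiles, and the 1,2-metallate shifts induced by π-allyl and propargyl palladium species show that a delocalised carbon ligand can take the place of the aryl group; a benzylic chloride has not been shown. No ring is closed. The one new stereocentre, C1, is fixed by the face of the vinyl group that the twofold-symmetric diamine–nickel fragment binds, because the migration is stereospecifically anti and C1 is not touched again in this step. The metallate shift must outrun direct aryl or vinyl transfer to nickel, benzyl homocoupling and the uncatalysed, racemic alkylation of 15: the two ortho-methoxy groups slow transmetallation of ring C while their donor effect raises its migratory aptitude, slow addition keeps 12 dilute, and a chloride in THF without polar cosolvent ionises slowly in spite of the electron-rich ring B. Exchange with two equivalents of t-BuLi leaves no alkyl bromide to compete as an electrophile, and the neutral, 1,2-disubstituted stilbene should bind nickel far less well than the anionic terminal vinyl boronate.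

Step 10
Reactants: 16 the (1R)-benzylic pinacol boronate of step 9; 17 4-bromophenol
Product: 21 4-[(1S)-1-{2,6-dimethoxy-4-[(E)-2-[4-(methoxymethoxy)phenyl]ethenyl]phenyl}-3-[2-methoxy-4-(methoxymethoxy)phenyl]propyl]phenol, via lithium 4-lithiophenolate 18 (not isolated), via dilithium boronate complex 19 (not isolated), via 4-borylcyclohexadienone 20 (not isolated)
Conditions: 17 (1.5 equiv), t-BuLi (3 equiv per 17), THF, −78 → 0 °C; 16, −78 °C → rt; Ph3BiF2, −78 °C → rt; aq. NH4Cl
Reagents that add atoms: tert-butyllithium, [Li]C(C)(C)C (gives only the lithium of 18 and 19; nothing of it stays in 21)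
Why: Known enantiospecific sp2–sp3 coupling of boronic esters with para-lithiated phenolates, in which pentavalent bismuth activates the phenolate oxygen of 19, C1 migrates from boron to the ipso carbon of ring A with retention to give dienone 20, and loss of the boryl group restores the aromatic ring without touching the acetals, the methyl ethers or the stilbene.

Step 11
Reactants: 21 the ring A phenol of step 10
Product: 22 1,3-dimethoxy-2-[(1S)-1-(4-methoxyphenyl)-3-[2-methoxy-4-(methoxymethoxy)phenyl]propyl]-5-[(E)-2-[4-(methoxymethoxy)phenyl]ethenyl]benzene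
Conditions: MeI, K2CO3, acetone, rt → 40 °C
Reagents that add atoms: iodomethane, CI
Why: Williamson ether synthesis on the only free phenol, the oxygens of rings B and D being masked as acetals.

Step 12
Reactants: 22 the bis(methoxymethyl) ether of step 11
Product: 23 4-[(3S)-3-{4-[(E)-2-(4-hydroxyphenyl)ethenyl]-2,6-dimethoxyphenyl}-3-(4-methoxyphenyl)propyl]-3-methoxyphenol (target)
Conditions: 2 M aq. HCl, MeOH/THF, 45 °C
Reagents that add atoms: none
Why: Acid-catalysed acetal hydrolysis frees both phenols, while dilute acid should leave the aryl methyl ethers, the E-alkene and the diarylmethine stereocentre (no acidic hydrogen, no leaving group) unchanged.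

Compound list
1 | 4-bromo-3,5-dimethoxybenzaldehyde | COc1cc(C=O)cc(OC)c1Br | starting material
2 | (4-bromo-3,5-dimethoxyphenyl)methanol | COc1cc(CO)cc(OC)c1Br | intermediate
3 | 2-bromo-5-(bromomethyl)-1,3-dimethoxybenzene | COc1cc(CBr)cc(OC)c1Br | intermediate
4 | diethyl [(4-bromo-3,5-dimethoxyphenyl)methyl]phosphonate | CCOP(=O)(Cc1cc(OC)c(Br)c(OC)c1)OCC | intermediate
5 | 4-hydroxybenzaldehyde | O=Cc1ccc(O)cc1 | starting material
6 | 4-(methoxymethoxy)benzaldehyde | COCOc1ccc(C=O)cc1 | intermediate
7 | 2-bromo-1,3-dimethoxy-5-[(E)-2-[4-(methoxymethoxy)phenyl]ethenyl]benzene | COCOc1ccc(/C=C/c2cc(OC)c(Br)c(OC)c2)cc1 | intermediate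
8 | 4-hydroxy-2-methoxybenzaldehyde | COc1cc(O)ccc1C=O | starting material
9 | 2-methoxy-4-(methoxymethoxy)benzaldehyde | COCOc1ccc(C=O)c(OC)c1 | intermediate
10 | [2-methoxy-4-(methoxymethoxy)phenyl]methanol | COCOc1ccc(CO)c(OC)c1 | intermediate
11 | [2-methoxy-4-(methoxymethoxy)phenyl]methyl methanesulfonate (formed in situ) | COCOc1ccc(COS(C)(=O)=O)c(OC)c1 | intermediate
12 | 1-(chloromethyl)-2-methoxy-4-(methoxymethoxy)benzene | COCOc1ccc(CCl)c(OC)c1 | intermediate
13 | 2-ethenyl-4,4,5,5-tetramethyl-1,3,2-dioxaborolane | C=CB1OC(C)(C)C(C)(C)O1 | starting material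
14 | {2,6-dimethoxy-4-[(E)-2-[4-(methoxymethoxy)phenyl]ethenyl]phenyl}lithium (formed in situ) | [Li]c1c(OC)cc(/C=C/c2ccc(OCOC)cc2)cc1OC | intermediate
15 | lithium {2,6-dimethoxy-4-[(E)-2-[4-(methoxymethoxy)phenyl]ethenyl]phenyl}(ethenyl)(pinacolato)borate (formed in situ) | [Li+].C=C[B-]1(c2c(OC)cc(/C=C/c3ccc(OCOC)cc3)cc2OC)OC(C)(C)C(C)(C)O1 | intermediate
16 | 2-[(1R)-1-{2,6-dimethoxy-4-[(E)-2-[4-(methoxymethoxy)phenyl]ethenyl]phenyl}-3-[2-methoxy-4-(methoxymethoxy)phenyl]propyl]-4,4,5,5-tetramethyl-1,3,2-dioxaborolane | CC1(C)OB([C@H](CCc2ccc(OCOC)cc2OC)c2c(OC)cc(/C=C/c3ccc(OCOC)cc3)cc2OC)OC1(C)C | intermediate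
17 | 4-bromophenol | Oc1ccc(Br)cc1 | starting material
18 | lithium 4-lithiophenolate (formed in situ) | [Li]Oc1ccc([Li])cc1 | intermediate
19 | dilithium (4-oxidophenyl)(pinacolato)borate bearing the (1R)-configured C1 alkyl group of 16 (formed in situ) | [Li+].[Li+].[O-]c1ccc(cc1)[B-]1([C@H](CCc2ccc(OCOC)cc2OC)c2c(OC)cc(/C=C/c3ccc(OCOC)cc3)cc2OC)OC(C)(C)C(C)(C)O1 | intermediate
20 | 4-(pinacolatoboryl)cyclohexa-2,5-dien-1-one bearing the (1S)-configured C1 alkyl group at C4 (formed in situ) | O=C1C=CC(C=C1)(B1OC(C)(C)C(C)(C)O1)[C@H](CCc1ccc(OCOC)cc1OC)c1c(OC)cc(/C=C/c2ccc(OCOC)cc2)cc1OC | intermediate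
21 | 4-[(1S)-1-{2,6-dimethoxy-4-[(E)-2-[4-(methoxymethoxy)phenyl]ethenyl]phenyl}-3-[2-methoxy-4-(methoxymethoxy)phenyl]propyl]phenol | Oc1ccc([C@H](CCc2ccc(OCOC)cc2OC)c2c(OC)cc(/C=C/c3ccc(OCOC)cc3)cc2OC)cc1 | intermediate
22 | 1,3-dimethoxy-2-[(1S)-1-(4-methoxyphenyl)-3-[2-methoxy-4-(methoxymethoxy)phenyl]propyl]-5-[(E)-2-[4-(methoxymethoxy)phenyl]ethenyl]benzene | COc1ccc([C@H](CCc2ccc(OCOC)cc2OC)c2c(OC)cc(/C=C/c3ccc(OCOC)cc3)cc2OC)cc1 | intermediate
23 | 4-[(3S)-3-{4-[(E)-2-(4-hydroxyphenyl)ethenyl]-2,6-dimethoxyphenyl}-3-(4-methoxyphenyl)propyl]-3-methoxyphenol | COc1ccc([C@H](CCc2ccc(O)cc2OC)c2c(OC)cc(/C=C/c3ccc(O)cc3)cc2OC)cc1 | target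

Total step count: 12. Longest linear sequence: 8 steps (1, 2, 3, 5, 9, 10, 11, 12).

Steps most likely to fail

1. Step 9 (new method).
- What may go wrong: the benzyl–nickel species may be drained by homocoupling or by direct aryl or vinyl transfer before it activates the vinyl group. Uncatalysed alkylation of the ate complex may erode the enantiomeric purity. Facial selectivity with a benzyl ligand on nickel may be poor.
- Fallback: known chemistry, sparteine-mediated lithiation–borylation. It sets out from 9 and 14, comes back at 16, and keeps the boron-to-carbon migration of ring C.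
- Building the carbamate: aldehyde 9 is extended with Ph3P=CHCO2Et (toluene, 80 °C) to ethyl (E)-3-[2-methoxy-4-(methoxymethoxy)phenyl]prop-2-enoate F1. This is hydrogenated (H2, Pd on carbon, EtOAc) to ethyl 3-[2-methoxy-4-(methoxymethoxy)phenyl]propanoate F2 and reduced (LiAlH4, THF) to 3-[2-methoxy-4-(methoxymethoxy)phenyl]propan-1-ol F3. Carbamoylation (iPr2NCOCl, Et3N, CH2Cl2, reflux) then gives 3-[2-methoxy-4-(methoxymethoxy)phenyl]propyl N,N-diisopropylcarbamate F4.
- Building the aryl boronate: aryllithium 14 is quenched with iPrOBpin to give 2-{2,6-dimethoxy-4-[(E)-2-[4-(methoxymethoxy)phenyl]ethenyl]phenyl}-4,4,5,5-tetramethyl-1,3,2-dioxaborolane F5.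
- Lithiation: s-BuLi/(−)-sparteine (Et2O, −78 °C, slightly less base than F4 so that none is left for the stilbene) removes the pro-S hydrogen next to oxygen and gives the configurationally stable (1S)-1-lithio carbamate F6. At this temperature the carbamate carbonyl steers the base, and ring lithiation between the two ether oxygens of ring B should lag behind.
- Borylation and migration: F5 is borylated by F6 with retention to give the lithium boronate complex F7. Warming (Et2O, reflux) drives 1,2-migration of ring C with inversion and loss of the carbamate, giving 16 with the (1R) configuration.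

2. Step 10.
- What may go wrong: the hindered boron of 16 may form the ate complex incompletely. The pentavalent bismuth reagent may also oxidise the electron-rich benzylic C–B bond or the stilbene by one-electron paths, with loss of stereospecificity.
- Fallback: a transition-metal coupling in place of the boronate rearrangement, setting out from 16 and coming back at 22, past 21 and step 11. It is the stereoretentive Suzuki–Miyaura coupling known for secondary benzylic pinacol boronates, run with 4-iodoanisole (Pd2(dba)3, excess PPh3, Ag2O, DME, 85 °C). It makes no new compound (F0).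

3. Step 8.
- What may go wrong: the electron-rich benzyl chloride may ionise on concentration or storage and alkylate its own ring (oligomerisation), or it may hydrolyse during the wash.
- Fallback: a storable C–O electrophile replaces the halide, setting out from 10 and coming back at 16. Alcohol 10 is acylated (ClCO2Me, pyridine, CH2Cl2, 0 °C) to [2-methoxy-4-(methoxymethoxy)phenyl]methyl methyl carbonate F8, which can be purified and kept.
- Use of F8: it takes the place of 12 in step 9. Insertion of zerovalent nickel into the benzylic C–O bond of such carbonates, known from benzylic substitution and cross-coupling, should lead to the same η3-benzyl nickel species, with methyl carbonate as a weakly coordinating leaving group.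

Further compounds
F1 | step 9 | ethyl (E)-3-[2-methoxy-4-(methoxymethoxy)phenyl]prop-2-enoate | CCOC(=O)/C=C/c1ccc(OCOC)cc1OC
F2 | step 9 | ethyl 3-[2-methoxy-4-(methoxymethoxy)phenyl]propanoate | CCOC(=O)CCc1ccc(OCOC)cc1OC
F3 | step 9 | 3-[2-methoxy-4-(methoxymethoxy)phenyl]propan-1-ol | OCCCc1ccc(OCOC)cc1OC
F4 | step 9 | 3-[2-methoxy-4-(methoxymethoxy)phenyl]propyl N,N-diisopropylcarbamate | CC(C)N(C(C)C)C(=O)OCCCc1ccc(OCOC)cc1OC
F5 | step 9 | 2-{2,6-dimethoxy-4-[(E)-2-[4-(methoxymethoxy)phenyl]ethenyl]phenyl}-4,4,5,5-tetramethyl-1,3,2-dioxaborolane | COCOc1ccc(/C=C/c2cc(OC)c(B3OC(C)(C)C(C)(C)O3)c(OC)c2)cc1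
F6 | step 9 | (1S)-1-lithio-3-[2-methoxy-4-(methoxymethoxy)phenyl]propyl N,N-diisopropylcarbamate (as its sparteine complex) | [Li][C@@H](CCc1ccc(OCOC)cc1OC)OC(=O)N(C(C)C)C(C)C
F7 | step 9 | lithium boronate complex of F5 and F6, (1S) at the carbamoyloxy carbon | [Li+].COCOc1ccc(/C=C/c2cc(OC)c(c(OC)c2)[B-]2(OC(C)(C)C(C)(C)O2)[C@@H](CCc2ccc(OCOC)cc2OC)OC(=O)N(C(C)C)C(C)C)cc1
F0 | step 10 | none | none
F8 | step 8 | [2-methoxy-4-(methoxymethoxy)phenyl]methyl methyl carbonate | COC(=O)OCc1ccc(OCOC)cc1OC
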